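The cyclohexene ring (C1, C2, C3=C4, C4a, C8a) is disconnected at C1–C2. Its precursor is a cis-fused thiolane in which sulfur bridges C1, which carries an ester, and C4, which carries the (E,E)-dienyl chain. S-Methylation and deprotonation give a sulfonium ylide whose [2,3]-sigmatropic shift turns the five-membered sulfur ring into the six-membered carbocycle. One operation forms C1–C2, places the double bond at C3=C4, sets C2 and leaves sulfur as a removable group on C1. The step exploits the allylic position of C2 next to the trisubstituted C3=C4 bond and the carboxyl-derived carbon on C1. The thiolane comes from an asymmetric Diels–Alder adduct by thioether formation and Michael–alkylation.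

Key step: step 8

Remark: the locants C1–C8a of the target's octahydronaphthalene core are used for the corresponding carbons of every intermediate in the explanations; diene 2 is taken as purchasable, and 24 is isolated as the free acid after acidification.

Step 1
Reactants: 1 pent-1-en-3-one; 2 2-(triisopropylsilyloxy)buta-1,3-diene
Product: 3 (S)-1-[4-(triisopropylsilyloxy)cyclohex-3-en-1-yl]propan-1-one
Conditions: chiral o-tolyl-oxazaborolidinium triflimide from diphenylprolinol (10 mol %, the enantiomer that gives (S)-3), CH2Cl2, −78 °C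
Reagents that add atoms: none
Why: Enantioselective Lewis-acid-catalysed Diels–Alder reaction in which the 2-siloxy diene gives the 1,4-adduct and the chiral boron cation shields one face of the bound enone, which sets C4a and stores its configuration in the position of the enol ether double bond (C7=C8).

Step 2
Reactants: 3 (S)-1-[4-(triisopropylsilyloxy)cyclohex-3-en-1-yl]propan-1-one; 4 (E)-2-methylbut-2-enal
Product: 7 (2E,4E)-2,4-dimethyl-1-[(1S)-4-(triisopropylsilyloxy)cyclohex-3-en-1-yl]hexa-2,4-dien-1-one, via aldol adduct 5 (not isolated), via aldol mesylate 6 (not isolated)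
Conditions: LiN(i-Pr)2, THF, −78 °C; 4; MsCl, −78 → 0 °C; DBU, 0 °C
Reagents that add atoms: none
Why: Aldol condensation in which kinetic enolisation on the CH2 side of the ethyl ketone, addition to the enal and E1cB loss of mesylate should give the thermodynamically preferred (E)-α-methyl enone without touching C4a.

Step 3
Reactants: 7 (2E,4E)-2,4-dimethyl-1-[(1S)-4-(triisopropylsilyloxy)cyclohex-3-en-1-yl]hexa-2,4-dien-1-one
Product: 8 (1R,2E,4E)-2,4-dimethyl-1-[(1S)-4-(triisopropylsilyloxy)cyclohex-3-en-1-yl]hexa-2,4-dien-1-ol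
Conditions: 2-methyl-CBS-oxazaborolidine (20 mol %, whichever enantiomer gives the (R)-alcohol), catecholborane, toluene, −78 °C
Reagents that add atoms: none
Why: CBS reduction in which the α-branched dienyl group acts as the large substituent, so that reagent control by the chosen enantiomer should set the carbinol carbon (C4) as (R) whatever the neighbouring ring stereocentre.

Step 4
Reactants: 8 (1R,2E,4E)-2,4-dimethyl-1-[(1S)-4-(triisopropylsilyloxy)cyclohex-3-en-1-yl]hexa-2,4-dien-1-ol
Product: 9 (4S)-4-[(1R,2E,4E)-1-hydroxy-2,4-dimethylhexa-2,4-dien-1-yl]cyclohex-2-en-1-one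
Conditions: Pd(OAc)2 (1.1 equiv), MeCN, 40 °C
Reagents that add atoms: none
Why: Saegusa–Ito oxidation in which the enol ether of fixed position is palladated at C8 and β-hydride loss from C8a should give the enone on that side only, so that C4a stays a stereocentre.

Step 5
Reactants: 9 (4S)-4-[(1R,2E,4E)-1-hydroxy-2,4-dimethylhexa-2,4-dien-1-yl]cyclohex-2-en-1-one; 10 methyl sulfanylacetate
Product: 11 methyl 2-({(1S,2E,4E)-2,4-dimethyl-1-[(1S)-4-oxocyclohex-2-en-1-yl]hexa-2,4-dien-1-yl}sulfanyl)acetate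
Conditions: PPh3, DIAD, THF, −20 → 0 °C
Reagents that add atoms: none
Why: Mitsunobu thioetherification with the acidic thiol, in which SN2 displacement of the oxyphosphonium group should invert C4 to the (S)-sulfide.

Step 6
Reactants: 11 methyl 2-({(1S,2E,4E)-2,4-dimethyl-1-[(1S)-4-oxocyclohex-2-en-1-yl]hexa-2,4-dien-1-yl}sulfanyl)acetate
Product: 13 methyl (1R,3S,3aS,7R,7aR)-7-methyl-3-[(2E,4E)-4-methylhexa-2,4-dien-2-yl]-6-oxooctahydro-2-benzothiophene-1-carboxylate, via lithium enolate 12 (not isolated)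
Conditions: 11 added to LiN(SiMe3)2 (1.05 equiv), THF, −78 °C; then MeI, DMPU, −78 → −30 °C
Reagents that add atoms: iodomethane CI
Why: Intramolecular Michael addition (5-exo) of the sulfur- and ester-flanked carbanion, the most acidic site for the silylamide base, should close the thiolane cis-fused (setting C8a) and leave the C7 enolate regiospecifically, which is methylated at C8 anti to the new C8a–C1 bond as in conjugate addition–alkylation.

Step 7
Reactants: 13 methyl (1R,3S,3aS,7R,7aR)-7-methyl-3-[(2E,4E)-4-methylhexa-2,4-dien-2-yl]-6-oxooctahydro-2-benzothiophene-1-carboxylate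
Product: 14 methyl (1R,3S,3aS,6S,7R,7aR)-6-hydroxy-7-methyl-3-[(2E,4E)-4-methylhexa-2,4-dien-2-yl]octahydro-2-benzothiophene-1-carboxylate
Conditions: LiBH(s-Bu)3, THF, −78 °C; aq. NH4Cl
Reagents that add atoms: none
Why: Ketone reduction by the bulky borohydride, which should deliver hydride anti to the adjacent C8 methyl group as with 2-methylcyclohexanone and so give the C7 alcohol cis to that methyl group.

Step 8
Reactants: 14 methyl (1R,3S,3aS,6S,7R,7aR)-6-hydroxy-7-methyl-3-[(2E,4E)-4-methylhexa-2,4-dien-2-yl]octahydro-2-benzothiophene-1-carboxylate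
Product: 17 methyl (1R,2S,4aR,7S,8R,8aS)-2-[(2E)-but-2-en-2-yl]-7-hydroxy-3,8-dimethyl-1-(methylsulfanyl)-1,2,4a,5,6,7,8,8a-octahydronaphthalene-1-carboxylate, via thiolanium triflate 15 (not isolated), via sulfonium ylide 16 (not isolated)
Conditions: MeOTf (1.05 equiv), CH2Cl2, −40 → 0 °C; then DBU, −40 °C → rt
Reagents that add atoms: methyl trifluoromethanesulfonate COS(=O)(=O)C(F)(F)F
Why: Proposed new method: S-methylation gives the cis-fused thiolanium salt 15, DBU removes the proton at C1 (the only one flanked by the sulfonium centre and the ester) and the stabilised ylide 16 rearranges by a [2,3]-sigmatropic shift in which C1 bonds to C2 (the terminus of the alkenyl unit on C4), the S–C4 bond breaks and the double bond moves to C3=C4. The closest known reaction types are the ring-growing [2,3] shifts of 2-vinylthiacycloalkane sulfonium ylides, in which the ylide carbon is exocyclic, and the enolate Claisen carbocyclisation of alkenyl lactones as the [3,3] counterpart; here the ylide carbon and the allylic carbon both lie in the thiolane, so the heterocycle is enlarged to a carbocycle and sulfur is left outside the ring. The six-membered ring closes through the five-centre envelope transition state of the [2,3] shift, bridged by the C4a–C8a bond (a 7-thianorbornene-like array with two long partial bonds), suprafacially on the allyl unit. C2 is set by the (E)-geometry of the migrating double bond together with the convex-face position of the dienyl group (cis to H4a and H8a), which puts the butenyl group exo and H2 on the side of the ring-fusion hydrogens, while at C1 sulfur stays on the face it departs from, so the ester is cis to H2 and H8a. The step needs S- before O-methylation (sulfide against a hindered secondary alcohol at low temperature), ylide formation at C1 and not at C4 or S-methyl (secured by the ester) and the [2,3] shift ahead of a [1,2] shift or ring-opening elimination (favoured by the strong driving force from ylide to neutral sulfide and by the short tether that holds C1 over the diene terminus).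

Step 9
Reactants: 17 methyl (1R,2S,4aR,7S,8R,8aS)-2-[(2E)-but-2-en-2-yl]-7-hydroxy-3,8-dimethyl-1-(methylsulfanyl)-1,2,4a,5,6,7,8,8a-octahydronaphthalene-1-carboxylate
Product: 19 methyl (1S,2S,4aS,7S,8R,8aS)-2-[(2E)-but-2-en-2-yl]-7-hydroxy-3,8-dimethyl-1,2,4a,5,6,7,8,8a-octahydronaphthalene-1-carboxylate, via C1-epimeric ester 18 (not isolated)
Conditions: Bu3SnH, AIBN, toluene, 90 °C; then NaOMe, MeOH, rt
Reagents that add atoms: none
Why: Radical desulfurisation, in which the stannyl radical attacks sulfur and releases the tertiary α-ester radical that takes up hydrogen, is followed by methoxide equilibration of the epimerisable C1 to the ester that is trans to both the C2 butenyl group and the C8a–C8 bond (all three pseudo-equatorial), which sets C1.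

Step 10
Reactants: 19 methyl (1S,2S,4aS,7S,8R,8aS)-2-[(2E)-but-2-en-2-yl]-7-hydroxy-3,8-dimethyl-1,2,4a,5,6,7,8,8a-octahydronaphthalene-1-carboxylate
Product: 20 (1S,2S,4aS,7S,8R,8aS)-2-[(2E)-but-2-en-2-yl]-7-hydroxy-3,8-dimethyl-1,2,4a,5,6,7,8,8a-octahydronaphthalene-1-carbaldehyde
Conditions: i-Bu2AlH (2.2 equiv), CH2Cl2, −78 °C; aq. potassium sodium tartrate
Reagents that add atoms: none
Why: Partial ester reduction in which the tetrahedral aluminium hemiacetal persists at −78 °C and should release the aldehyde only on work-up, with C1 kept in its thermodynamically preferred configuration.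

Step 11
Reactants: 20 (1S,2S,4aS,7S,8R,8aS)-2-[(2E)-but-2-en-2-yl]-7-hydroxy-3,8-dimethyl-1,2,4a,5,6,7,8,8a-octahydronaphthalene-1-carbaldehyde; 21 ethyl (E)-4-(diethoxyphosphoryl)but-2-enoate
Product: 22 ethyl (2E,4E)-5-[(1S,2S,4aS,7S,8R,8aR)-2-[(2E)-but-2-en-2-yl]-7-hydroxy-3,8-dimethyl-1,2,4a,5,6,7,8,8a-octahydronaphthalen-1-yl]penta-2,4-dienoate
Conditions: LiN(SiMe3)2 (2.2 equiv), THF, −78 → 0 °C
Reagents that add atoms: none
Why: Horner–Wadsworth–Emmons olefination with the vinylogous phosphonate, which should give the (2E,4E)-dienoate.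

Step 12
Reactants: 22 ethyl (2E,4E)-5-[(1S,2S,4aS,7S,8R,8aR)-2-[(2E)-but-2-en-2-yl]-7-hydroxy-3,8-dimethyl-1,2,4a,5,6,7,8,8a-octahydronaphthalen-1-yl]penta-2,4-dienoate
Product: 24 (2E,4E)-5-[(1S,2S,4aS,7S,8R,8aR)-2-[(2E)-but-2-en-2-yl]-3,8-dimethyl-7-(sulfooxy)-1,2,4a,5,6,7,8,8a-octahydronaphthalen-1-yl]penta-2,4-dienoic acid, via sulfated ethyl ester 23 (not isolated)
Conditions: SO3·pyridine, pyridine, rt; then LiOH, THF–H2O, rt; aq. HCl to pH 2
Reagents that add atoms: sulfur trioxide–pyridine complex [O-]S(=O)(=O)[n+]1ccccc1; lithium hydroxide [Li+].[OH-]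
Why: O-Sulfation of the secondary alcohol followed by saponification of the ethyl ester, to which the alkyl sulfate monoester should be inert, and acidification to the free acid.

Compound list
1 | pent-1-en-3-one (ethyl vinyl ketone) | CCC(=O)C=C | starting material
2 | 2-(triisopropylsilyloxy)buta-1,3-diene | C=CC(=C)O[Si](C(C)C)(C(C)C)C(C)C | starting material
3 | (S)-1-[4-(triisopropylsilyloxy)cyclohex-3-en-1-yl]propan-1-one | CCC(=O)[C@H]1CCC(O[Si](C(C)C)(C(C)C)C(C)C)=CC1 | intermediate
4 | (E)-2-methylbut-2-enal (tiglic aldehyde) | C/C=C(\C)C=O | starting material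
5 | (4E)-3-hydroxy-2,4-dimethyl-1-[(1S)-4-(triisopropylsilyloxy)cyclohex-3-en-1-yl]hex-4-en-1-one (aldol adduct, both new centres undefined) | C/C=C(\C)C(O)C(C)C(=O)[C@H]1CCC(O[Si](C(C)C)(C(C)C)C(C)C)=CC1 | intermediate (not isolated)
6 | methanesulfonate of 5 | C/C=C(\C)C(OS(C)(=O)=O)C(C)C(=O)[C@H]1CCC(O[Si](C(C)C)(C(C)C)C(C)C)=CC1 | intermediate (not isolated)
7 | (2E,4E)-2,4-dimethyl-1-[(1S)-4-(triisopropylsilyloxy)cyclohex-3-en-1-yl]hexa-2,4-dien-1-one | C/C=C(\C)/C=C(\C)C(=O)[C@H]1CCC(O[Si](C(C)C)(C(C)C)C(C)C)=CC1 | intermediate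
8 | (1R,2E,4E)-2,4-dimethyl-1-[(1S)-4-(triisopropylsilyloxy)cyclohex-3-en-1-yl]hexa-2,4-dien-1-ol | C/C=C(\C)/C=C(\C)[C@H](O)[C@H]1CCC(O[Si](C(C)C)(C(C)C)C(C)C)=CC1 | intermediate
9 | (4S)-4-[(1R,2E,4E)-1-hydroxy-2,4-dimethylhexa-2,4-dien-1-yl]cyclohex-2-en-1-one | C/C=C(\C)/C=C(\C)[C@H](O)[C@H]1CCC(=O)C=C1 | intermediate
10 | methyl sulfanylacetate (methyl thioglycolate) | COC(=O)CS | starting material
11 | methyl 2-({(1S,2E,4E)-2,4-dimethyl-1-[(1S)-4-oxocyclohex-2-en-1-yl]hexa-2,4-dien-1-yl}sulfanyl)acetate | C/C=C(\C)/C=C(\C)[C@@H](SCC(=O)OC)[C@H]1CCC(=O)C=C1 | intermediate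
12 | lithium (1R,3S,3aS,7aR)-1-(methoxycarbonyl)-3-[(2E,4E)-4-methylhexa-2,4-dien-2-yl]-1,3,3a,4,5,7a-hexahydro-2-benzothiophen-6-olate (enolate of the cyclised ketone) | C/C=C(\C)/C=C(\C)[C@H]1S[C@@H](C(=O)OC)[C@@H]2C=C([O-])CC[C@H]12.[Li+] | intermediate (not isolated)
13 | methyl (1R,3S,3aS,7R,7aR)-7-methyl-3-[(2E,4E)-4-methylhexa-2,4-dien-2-yl]-6-oxooctahydro-2-benzothiophene-1-carboxylate (cis-fused; C1 epimers converge later) | C/C=C(\C)/C=C(\C)[C@H]1S[C@@H](C(=O)OC)[C@@H]2[C@@H](C)C(=O)CC[C@H]12 | intermediate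
14 | methyl (1R,3S,3aS,6S,7R,7aR)-6-hydroxy-7-methyl-3-[(2E,4E)-4-methylhexa-2,4-dien-2-yl]octahydro-2-benzothiophene-1-carboxylate | C/C=C(\C)/C=C(\C)[C@H]1S[C@@H](C(=O)OC)[C@@H]2[C@@H](C)[C@@H](O)CC[C@H]12 | intermediate
15 | S-methylthiolanium trifluoromethanesulfonate of 14 (2-methyl-octahydro-2-benzothiophen-2-ium salt, either configuration at sulfur) | C/C=C(\C)/C=C(\C)[C@H]1[S+](C)[C@@H](C(=O)OC)[C@@H]2[C@@H](C)[C@@H](O)CC[C@H]12.[O-]S(=O)(=O)C(F)(F)F | intermediate (not isolated)
16 | sulfonium ylide of 15 (carbanion at C1, stabilised by the ester) | C/C=C(\C)/C=C(\C)[C@H]1[S+](C)[C-](C(=O)OC)[C@@H]2[C@@H](C)[C@@H](O)CC[C@H]12 | intermediate (not isolated)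
17 | methyl (1R,2S,4aR,7S,8R,8aS)-2-[(2E)-but-2-en-2-yl]-7-hydroxy-3,8-dimethyl-1-(methylsulfanyl)-1,2,4a,5,6,7,8,8a-octahydronaphthalene-1-carboxylate | C/C=C(\C)[C@H]1C(C)=C[C@H]2CC[C@H](O)[C@H](C)[C@H]2[C@]1(SC)C(=O)OC | intermediate
18 | methyl (1R,2S,4aS,7S,8R,8aS)-2-[(2E)-but-2-en-2-yl]-7-hydroxy-3,8-dimethyl-1,2,4a,5,6,7,8,8a-octahydronaphthalene-1-carboxylate (C1 epimer of 19) | C/C=C(\C)[C@H]1C(C)=C[C@H]2CC[C@H](O)[C@H](C)[C@H]2[C@H]1C(=O)OC | intermediate (not isolated)
19 | methyl (1S,2S,4aS,7S,8R,8aS)-2-[(2E)-but-2-en-2-yl]-7-hydroxy-3,8-dimethyl-1,2,4a,5,6,7,8,8a-octahydronaphthalene-1-carboxylate | C/C=C(\C)[C@H]1C(C)=C[C@H]2CC[C@H](O)[C@H](C)[C@H]2[C@@H]1C(=O)OC | intermediate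
20 | (1S,2S,4aS,7S,8R,8aS)-2-[(2E)-but-2-en-2-yl]-7-hydroxy-3,8-dimethyl-1,2,4a,5,6,7,8,8a-octahydronaphthalene-1-carbaldehyde | C/C=C(\C)[C@H]1C(C)=C[C@H]2CC[C@H](O)[C@H](C)[C@H]2[C@@H]1C=O | intermediate
21 | ethyl (E)-4-(diethoxyphosphoryl)but-2-enoate (triethyl 4-phosphonocrotonate) | CCOC(=O)/C=C/CP(=O)(OCC)OCC | starting material
22 | ethyl (2E,4E)-5-[(1S,2S,4aS,7S,8R,8aR)-2-[(2E)-but-2-en-2-yl]-7-hydroxy-3,8-dimethyl-1,2,4a,5,6,7,8,8a-octahydronaphthalen-1-yl]penta-2,4-dienoate | C/C=C(\C)[C@H]1C(C)=C[C@H]2CC[C@H](O)[C@H](C)[C@H]2[C@@H]1/C=C/C=C/C(=O)OCC | intermediate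
23 | ethyl (2E,4E)-5-[(1S,2S,4aS,7S,8R,8aR)-2-[(2E)-but-2-en-2-yl]-3,8-dimethyl-7-(sulfooxy)-1,2,4a,5,6,7,8,8a-octahydronaphthalen-1-yl]penta-2,4-dienoate | C/C=C(\C)[C@H]1C(C)=C[C@H]2CC[C@H](OS(=O)(=O)O)[C@H](C)[C@H]2[C@@H]1/C=C/C=C/C(=O)OCC | intermediate (not isolated)
24 | (2E,4E)-5-[(1S,2S,4aS,7S,8R,8aR)-2-[(2E)-but-2-en-2-yl]-3,8-dimethyl-7-(sulfooxy)-1,2,4a,5,6,7,8,8a-octahydronaphthalen-1-yl]penta-2,4-dienoic acid | C/C=C(\C)[C@H]1C(C)=C[C@H]2CC[C@H](OS(=O)(=O)O)[C@H](C)[C@H]2[C@@H]1/C=C/C=C/C(=O)O | target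

Total step count: 12. Longest linear sequence: 12 steps (from 1 and 2 to 24).

Steps most likely to fail

Step 8 (the ring expansion). The ylide may not reach the bridged five-centre transition state and may instead undergo a [1,2] shift or ring-opening elimination. The dienylic sulfonium salt may also ionise before it is deprotonated. The fallback reaches the same bond stepwise with known reactions, setting out from 14 and coming back at 17. After S-methylation with MeOTf, the thiolanium ring is opened at the dienylic carbon with Bu4NOAc. This should give the ring-opened acetate methyl 2-[(1R,2R,3S,6S)-6-[(2E,4E)-1-(acetyloxy)-2,4-dimethylhexa-2,4-dien-1-yl]-3-hydroxy-2-methylcyclohexyl]-2-(methylsulfanyl)acetate F4; allylic isomers of the acetate would converge in the next operation, and demethylated material returns 14. The lithium enolate of F4 (LiN(SiMe3)2) is then cyclised by intramolecular allylic alkylation with Pd(PPh3)4, a source of zerovalent palladium. Ring closure at C2 should be preferred over the four- and eight-membered alternatives and gives 17, without the stereochemical control of the concerted shift at C2.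

Step 6 (Michael addition and methylation). The base may also deprotonate the enone. An anion at C4a would expel the thiolate and erase the C4 and C4a stereocentres, and proton exchange may scramble the enolate before it is methylated. The fallback sets out from 11 and comes back at 13. Deprotonation with LiN(SiMe3)2 in the presence of Me3SiCl at −100 °C traps the ester enolate as the silyl ketene acetal [(1-methoxy-2-{[(1S,2E,4E)-2,4-dimethyl-1-[(1S)-4-oxocyclohex-2-en-1-yl]hexa-2,4-dien-1-yl]sulfanyl}ethenyl)oxy]trimethylsilane F2; material silylated on the enone instead returns 11 on hydrolysis. Catalytic Me3SiOTf then promotes an intramolecular Mukaiyama–Michael addition to the silyl enol ether methyl (1R,3S,3aS,7aR)-3-[(2E,4E)-4-methylhexa-2,4-dien-2-yl]-6-(trimethylsilyloxy)-1,3,3a,4,5,7a-hexahydro-2-benzothiophene-1-carboxylate F3. F3 is methylated regiospecifically with BnMe3NF and MeI to give 13.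

Step 5 (thiol Mitsunobu reaction). Configuration at the dienylic carbon may be lost through ionisation or SN2′ attack, and the thiol may be consumed by the azodicarboxylate. The fallback sets out from 9 and comes back at 11. The Mitsunobu reaction is run with thioacetic acid, a more acidic and better-behaved pronucleophile, to give with inversion the thioacetate S-[(1S,2E,4E)-2,4-dimethyl-1-[(1S)-4-oxocyclohex-2-en-1-yl]hexa-2,4-dien-1-yl] ethanethioate F1. The acetyl group is removed with pyrrolidine and the thiol is alkylated in the same flask with methyl bromoacetate and i-Pr2NEt to give 11.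

Further compounds
F1 | step 5 | S-[(1S,2E,4E)-2,4-dimethyl-1-[(1S)-4-oxocyclohex-2-en-1-yl]hexa-2,4-dien-1-yl] ethanethioate | C/C=C(\C)/C=C(\C)[C@@H](SC(C)=O)[C@H]1CCC(=O)C=C1
F2 | step 6 | [(1-methoxy-2-{[(1S,2E,4E)-2,4-dimethyl-1-[(1S)-4-oxocyclohex-2-en-1-yl]hexa-2,4-dien-1-yl]sulfanyl}ethenyl)oxy]trimethylsilane | C/C=C(\C)/C=C(\C)[C@@H](SC=C(OC)O[Si](C)(C)C)[C@H]1CCC(=O)C=C1
F3 | step 6 | methyl (1R,3S,3aS,7aR)-3-[(2E,4E)-4-methylhexa-2,4-dien-2-yl]-6-(trimethylsilyloxy)-1,3,3a,4,5,7a-hexahydro-2-benzothiophene-1-carboxylate | C/C=C(\C)/C=C(\C)[C@H]1S[C@@H](C(=O)OC)[C@@H]2C=C(O[Si](C)(C)C)CC[C@H]12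
F4 | step 8 | methyl 2-[(1R,2R,3S,6S)-6-[(2E,4E)-1-(acetyloxy)-2,4-dimethylhexa-2,4-dien-1-yl]-3-hydroxy-2-methylcyclohexyl]-2-(methylsulfanyl)acetate | C/C=C(\C)/C=C(\C)C(OC(C)=O)[C@H]1CC[C@H](O)[C@H](C)[C@H]1C(SC)C(=O)OC
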